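**Retrosynthetic overview**

1. Locants: the isochromene core is C1–C8a (2-pyranone ring O2/C1/C3/C4/C4a/C8a; carbocycle C4a–C8a). The side chain is C1′–C12′, counted from C5.
2. Last disconnections: O8–H comes from O8–SEM. Then the C4′–C5′ σ-bond, the centre of the skipped 1,5-diene C2′=C3′/C6′=C7′, is cut into (E)-geranyl-B(pin) (C10) and a C17 core whose C5 arm is CH2–CHCl–C(CH3)=CH2.
3. Enabling feature: C4′ and C5′ are both primary and allylic (to the methyl-branched C2′=C3′ and to C6′=C7′), and the quaternary C5 insulates the chain from the dienone and 2-pyranone rings. The C2′=C3′ bond can therefore be parked at C3′=C4′ with a leaving group on C2′, so that SN2′ attack of a C5′-metalated geranyl unit on C4′ forms the bond, adds ten carbons and restores the E-olefin in one event.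
4. The chloro arm is a prenyl group after ene-type chlorination. The prenyl group and the C5 stereocentre come from an enantioselective Pd-catalysed O6→C5 prenyl shift that dearomatises the carbocycle of a 6-prenyloxyisocoumarin.
5. Ring order: the benzene ring is bought (methyl atratate), the 2-pyranone ring is closed by lateral acylation and enol lactonisation, and the carbocycle is then dearomatised.

Key step: step 10

Assumption: the (R,R)-configured DACH-phenyl bisphosphine ligand is taken to give the (5S) product; if the sense of induction is the opposite, the (S,S) ligand is used and nothing else changes.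

**Step 1**
Reactants: 1 methyl atratate (methyl 2,4-dihydroxy-3,6-dimethylbenzoate)
Product: 2 methyl 3-formyl-4,6-dihydroxy-2,5-dimethylbenzoate
Conditions: Cl2CHOMe, TiCl4, CH2Cl2, 0 °C; then aq HCl
Reagents that add atoms: dichloromethyl methyl ether, COC(Cl)Cl; water, O
Why: Rieche formylation, in which the TiCl4-activated ether attacks the only free ring position (ortho to the 4-OH), so no regiochemical question arises.

**Step 2**
Reactants: 2 methyl 3-formyl-4,6-dihydroxy-2,5-dimethylbenzoate
Product: 3 methyl 2,4-dihydroxy-3,5,6-trimethylbenzoate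
Conditions: Et3SiH, CF3CO2H, 0 °C to rt
Reagents that add atoms: none
Why: Ionic hydrogenation of an electron-rich o-hydroxybenzaldehyde, in which protonation and hydride transfer run twice through the stabilised benzylic cation down to ArCH3 while the ester is inert.

**Step 3**
Reactants: 3 methyl 2,4-dihydroxy-3,5,6-trimethylbenzoate; 4 prenyl bromide
Product: 5 methyl 2-hydroxy-3,5,6-trimethyl-4-(3-methylbut-2-enyloxy)benzoate
Conditions: K2CO3, acetone, reflux
Reagents that add atoms: none
Why: Williamson ether synthesis; the 2-OH is locked in a hydrogen bond to the ester carbonyl, so the weak base ionises and alkylates only the 4-OH.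

**Step 4**
Reactants: 5 methyl 2-hydroxy-3,5,6-trimethyl-4-(3-methylbut-2-enyloxy)benzoate
Product: 6 methyl 3,5,6-trimethyl-4-(3-methylbut-2-enyloxy)-2-{[2-(trimethylsilyl)ethoxy]methoxy}benzoate
Conditions: NaH, SEMCl, DMF, 0 °C to rt
Reagents that add atoms: 2-(trimethylsilyl)ethoxymethyl chloride, C[Si](C)(C)CCOCCl
Why: Williamson-type acetal protection after full deprotonation; SEM is chosen because it later becomes a fluoride-labile vinylogous SEM ester and because its bulk screens the neighbouring ring carbon in step 7.

**Step 5**
Reactants: 6 methyl 3,5,6-trimethyl-4-(3-methylbut-2-enyloxy)-2-(SEM-oxy)benzoate; 7 N-methoxy-N-methylacetamide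
Product: 9 methyl 3,5-dimethyl-6-(2-oxopropyl)-4-(3-methylbut-2-enyloxy)-2-(SEM-oxy)benzoate, via benzylic lithium species 8 (not isolated)
Conditions: LDA, THF, −78 °C; then 7, −78 to 0 °C; aq NH4Cl
Reagents that add atoms: lithium diisopropylamide, [Li+].CC(C)[N-]C(C)C (lithium in 8 only)
Why: Lateral lithiation of an o-toluate followed by Weinreb ketone synthesis; only the methyl group ortho to the ester gives a conjugated anion, and the chelated tetrahedral adduct prevents over-addition.

**Step 6**
Reactants: 9 methyl 3,5-dimethyl-6-(2-oxopropyl)-4-(3-methylbut-2-enyloxy)-2-(SEM-oxy)benzoate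
Product: 10 3,5,7-trimethyl-6-(3-methylbut-2-enyloxy)-8-(SEM-oxy)-1H-isochromen-1-one
Conditions: DBU (cat.), 4 Å MS, PhMe, 90 °C
Reagents that add atoms: none
Why: Base-mediated enol lactonisation (6-exo-trig O-acylation of the conjugated enolate on the neighbouring ester), driven by removal of methanol and by the conjugation of the isocoumarin, under conditions that spare the acid-labile prenyl ether and SEM group.

**Step 7**
Reactants: 10 3,5,7-trimethyl-6-(3-methylbut-2-enyloxy)-8-(SEM-oxy)-1H-isochromen-1-one
Product: 11 (5S)-3,5,7-trimethyl-5-(3-methylbut-2-enyl)-8-(SEM-oxy)-1H-isochromene-1,6(5H)-dione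
Conditions: Pd2(dba)3·CHCl3 (2.5 mol %), (R,R)-DACH-phenyl bisphosphine ligand (6 mol %), degassed PhMe, 40 °C
Reagents that add atoms: none
Why: Tsuji–Trost-type asymmetric allylic dearomatisation run as an O6→C5 prenyl shift: Pd(0) ionises the twisted, di-ortho-substituted aryl prenyl ether, the phenoxide re-attacks the unsubstituted terminus of the π-prenyl–Pd complex through C5 (the naphthol-like position next to the ring fusion, whose attack keeps the 2-pyranone ring intact and creates the O8–C8=C7–C6=O vinylogous ester, whereas C7 is screened by the SEM group), and the chiral pocket of the ligand selects the face of the flat phenoxide, which sets C5 as S.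

**Step 8**
Reactants: 11 (5S)-3,5,7-trimethyl-5-(3-methylbut-2-enyl)-8-(SEM-oxy)-1H-isochromene-1,6(5H)-dione
Product: 12 (5S)-5-(2-chloro-3-methylbut-3-enyl)-3,5,7-trimethyl-8-(SEM-oxy)-1H-isochromene-1,6(5H)-dione (C2′ epimers)
Conditions: NCS, PhSeCl (5 mol %), CH2Cl2, rt
Reagents that add atoms: N-chlorosuccinimide, O=C1CCC(=O)N1Cl
Why: Selenium-catalysed ene-type allylic chlorination, in which PhSeCl engages the most electron-rich π bond (the prenyl olefin) and NCS oxidation of the allyl selenide with allylic displacement returns PhSeCl and the rearranged secondary chloride with an isopropenyl end; the new C2′ centre forms without control, which is harmless because step 10 erases it.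

**Step 9**
Reactants: 13 geranyl chloride
Product: 14 (E)-geranylboronic acid pinacol ester
Conditions: B2pin2, Pd2(dba)3 (1 mol %), THF, 60 °C
Reagents that add atoms: bis(pinacolato)diboron, CC1(C)OB(OC1(C)C)B1OC(C)(C)C(C)(C)O1
Why: Palladium-catalysed allylic borylation (Miyaura type), in which oxidative addition gives the π-geranyl–Pd complex and transmetalation with reductive elimination places boron on the primary terminus with the E geometry kept.

**Step 10**
Reactants: 12 (5S)-5-(2-chloro-3-methylbut-3-enyl)-3,5,7-trimethyl-8-(SEM-oxy)-1H-isochromene-1,6(5H)-dione (C2′ epimers); 14 (E)-geranylboronic acid pinacol ester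
Product: 16 (5S)-5-[(2E,6E)-farnesyl]-3,5,7-trimethyl-8-(SEM-oxy)-1H-isochromene-1,6(5H)-dione, via potassium geranyl(methoxy)pinacolborate 15 (not isolated)
Conditions: 14 premixed with KOMe, THF, 0 °C; then (IMes)CuCl (10 mol %), 12, 0 °C to rt
Reagents that add atoms: potassium methoxide, [K+].[O-]C (its atoms are in 15, not in 16)
Why: Proposed new method: borate 15 hands its geranyl group to the NHC–copper centre to give a σ-geranylcopper(I) with copper on the primary carbon C5′, which adds oxidatively, anti to chloride, to the unhindered methylene C4′ of the C3′=C4′ bond of 12 (SN2′), and the resulting allyl(geranyl)copper(III) collapses by C4′–C5′ reductive elimination before exchange with further 15 restarts the cycle. The closest known reaction types are the NHC–copper-catalysed γ-selective allyl–allyl coupling of allylboronates with allylic phosphates or chlorides, its multicomponent variant in which a substituted allylcopper couples through its copper-bearing carbon, and the classical SN2′ displacement of 3-acyloxy-2-methylalk-1-enes by organocopper reagents that gives E-trisubstituted olefins; new here are the γ,γ-disubstituted geranyl boronate and the 2-methyl-branched secondary chloride on a dienone core. No ring is closed and no stereocentre is created: C2′ is erased so both epimers converge on one product, and the quaternary, remote C5 is untouched. The new C2′=C3′ geometry is controlled by allylic strain in the SN2′ transition state, because with C2′–Cl aligned with the π system the bulky CH2–C5 arm turns away from the C4′ methylene that receives copper and ends trans to C4′ (E), while the C6′=C7′ geometry is carried over from 14 since copper stays on C5′. The step needs α-selectivity on the geranyl side and γ-selectivity on the chloride side, both secured by sterics, since any other pairing would build a quaternary carbon at C7′ or a branched centre at the neopentyl-like C2′. It also needs chemoselectivity over the core, secured by the absence of an acidic proton (O8–SEM), by binding all methoxide in 15, and by the fact that carbonyl addition of an allylcopper would have to pass through the tertiary C7′ onto the hindered, vinylogous-ester-deactivated C6=O.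

**Step 11**
Reactants: 16 (5S)-5-[(2E,6E)-farnesyl]-3,5,7-trimethyl-8-(SEM-oxy)-1H-isochromene-1,6(5H)-dione
Product: 18 5-farnesyl-isochromene (target), via tetrabutylammonium enolate 17 (not isolated)
Conditions: TBAF, THF, 0 °C; then 0.1 M aq HCl
Reagents that add atoms: tetrabutylammonium fluoride, CCCC[N+](CCCC)(CCCC)CCCC.[F-] (cation in 17 only)
Why: Fluoride-induced SEM cleavage, in which attack on silicon triggers β-fragmentation and expels the carboxylate-like C6/C8/C1 tricarbonyl enolate, so the reaction runs cold and without strong acid, leaves the triene, the lactone and C5 untouched, and gives the hydrogen-bonded C8 enol on mild acidification.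

**Compound list**

| No. | Name | SMILES | Role |
|---|---|---|---|
| 1 | methyl atratate (methyl 2,4-dihydroxy-3,6-dimethylbenzoate) | COC(=O)c1c(C)cc(O)c(C)c1O | starting material |
| 2 | methyl 3-formyl-4,6-dihydroxy-2,5-dimethylbenzoate | COC(=O)c1c(C)c(C=O)c(O)c(C)c1O | intermediate |
| 3 | methyl 2,4-dihydroxy-3,5,6-trimethylbenzoate | COC(=O)c1c(C)c(C)c(O)c(C)c1O | intermediate |
| 4 | prenyl bromide | CC(C)=CCBr | starting material |
| 5 | methyl 2-hydroxy-3,5,6-trimethyl-4-(3-methylbut-2-enyloxy)benzoate | COC(=O)c1c(C)c(C)c(OCC=C(C)C)c(C)c1O | intermediate |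
| 6 | methyl 3,5,6-trimethyl-4-(3-methylbut-2-enyloxy)-2-(SEM-oxy)benzoate | COC(=O)c1c(C)c(C)c(OCC=C(C)C)c(C)c1OCOCC[Si](C)(C)C | intermediate |
| 7 | N-methoxy-N-methylacetamide | CON(C)C(C)=O | starting material |
| 8 | benzylic lithium species of 6 (not isolated) | [Li]Cc1c(C)c(OCC=C(C)C)c(C)c(OCOCC[Si](C)(C)C)c1C(=O)OC | intermediate |
| 9 | methyl 3,5-dimethyl-6-(2-oxopropyl)-4-(3-methylbut-2-enyloxy)-2-(SEM-oxy)benzoate | COC(=O)c1c(CC(C)=O)c(C)c(OCC=C(C)C)c(C)c1OCOCC[Si](C)(C)C | intermediate |
| 10 | 3,5,7-trimethyl-6-(3-methylbut-2-enyloxy)-8-(SEM-oxy)-1H-isochromen-1-one | Cc1cc2c(C)c(OCC=C(C)C)c(C)c(OCOCC[Si](C)(C)C)c2c(=O)o1 | intermediate |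
| 11 | (5S)-3,5,7-trimethyl-5-(3-methylbut-2-enyl)-8-(SEM-oxy)-1H-isochromene-1,6(5H)-dione | CC(C)=CC[C@]1(C)C(=O)C(C)=C(OCOCC[Si](C)(C)C)c2c1cc(C)oc2=O | intermediate |
| 12 | (5S)-5-(2-chloro-3-methylbut-3-enyl)-3,5,7-trimethyl-8-(SEM-oxy)-1H-isochromene-1,6(5H)-dione (C2′ epimers) | C=C(C)C(Cl)C[C@]1(C)C(=O)C(C)=C(OCOCC[Si](C)(C)C)c2c1cc(C)oc2=O | intermediate |
| 13 | geranyl chloride | CC(C)=CCC/C(C)=C/CCl | starting material |
| 14 | (E)-geranylboronic acid pinacol ester | CC(C)=CCC/C(C)=C/CB1OC(C)(C)C(C)(C)O1 | intermediate |
| 15 | potassium geranyl(methoxy)pinacolborate (not isolated) | CC(C)=CCC/C(C)=C/C[B-]1(OC)OC(C)(C)C(C)(C)O1.[K+] | intermediate |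
| 16 | (5S)-5-[(2E,6E)-farnesyl]-3,5,7-trimethyl-8-(SEM-oxy)-1H-isochromene-1,6(5H)-dione | CC(C)=CCC/C(C)=C/CC/C(C)=C/C[C@]1(C)C(=O)C(C)=C(OCOCC[Si](C)(C)C)c2c1cc(C)oc2=O | intermediate |
| 17 | tetrabutylammonium enolate of 18 (not isolated) | CC(C)=CCC/C(C)=C/CC/C(C)=C/C[C@]1(C)C(=O)C(C)=C([O-])c2c1cc(C)oc2=O.CCCC[N+](CCCC)(CCCC)CCCC | intermediate |
| 18 | 5-farnesyl-isochromene, (5S)-5-[(2E,6E)-farnesyl]-8-hydroxy-3,5,7-trimethyl-1H-isochromene-1,6(5H)-dione | CC(C)=CCC/C(C)=C/CC/C(C)=C/C[C@]1(C)C(=O)C(C)=C(O)c2c1cc(C)oc2=O | target |

**Total step count:** 11. **Longest linear sequence:** 10 steps (steps 1–8, 10, 11); step 9 is the side branch.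

**Steps most likely to fail**

**1. Step 10 (proposed method).**
- What may go wrong: the geranyl group may be delivered through its tertiary γ-carbon, chloride may be displaced directly at C2′, the new olefin may form with eroded E geometry, or the organocopper may add to the dienone.
- Fallback: known allyl sulfone alkylation with reductive desulfonylation, forming the same C4′–C5′ bond. It sets out from 11 and 13.
- Allylic oxidation of the (E)-methyl group of 11 (cat. SeO2, t-BuOOH, CH2Cl2) should give the (E)-allylic alcohol F1, and an Appel reaction (CBr4, PPh3) the (E)-allylic bromide F2.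
- Compound 13 and PhSO2Na (DMF) give geranyl phenyl sulfone F3. Lithiated F3 (n-BuLi, THF, −78 °C) is alkylated at its α-carbon by F2 to the C5′-sulfone F4.
- Pd-catalysed hydride desulfonylation [PdCl2(dppp), LiHBEt3, THF, −20 °C], which keeps the position and geometry of the olefin, comes back to the route at 16.

**2. Step 7.**
- What may go wrong: poor facial selectivity in the attack of the flat phenoxide, return to oxygen, attack through the other ortho carbon, or loss of the prenyl unit by β-hydride elimination from the π-allyl complex. The product must also be kept at or below 40 °C to avoid [3,3] shifts of the allyl dienone.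
- Fallback: resolution instead of asymmetric catalysis. It sets out from 10.
- The shift is run with achiral Pd(PPh3)4 (THF, 40 °C) to give 11 together with its (5R)-enantiomer F5. Preparative chromatography on a chiral stationary phase (SFC) separates them, and the route is rejoined at 11.

**3. Step 8.**
- What may go wrong: electrophilic chlorine or selenium may attack the C7=C8 enol ether or C4–H of the pyranone instead of the prenyl olefin, or the C6 carbonyl oxygen may take part once the chloride is formed.
- Fallback: oxygen instead of chlorine as the C2′ leaving group, introduced photochemically. It sets out from 11.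
- A Schenck ene reaction (O2, tetraphenylporphyrin, visible light, CH2Cl2, 0 °C) should give the secondary allylic hydroperoxide F6, PPh3 reduces it to the allylic alcohol F7, and ClP(O)(OEt)2/DMAP gives the diethyl phosphate F8.
- F8 takes the place of 12 under the conditions of step 10 and comes back to the route at 16.

**Further compounds**

F1 | step 10 | (5S)-5-[(2E)-4-hydroxy-3-methylbut-2-enyl]-3,5,7-trimethyl-8-(SEM-oxy)-1H-isochromene-1,6(5H)-dione | OC/C(C)=C/C[C@]1(C)C(=O)C(C)=C(OCOCC[Si](C)(C)C)c2c1cc(C)oc2=O
F2 | step 10 | (5S)-5-[(2E)-4-bromo-3-methylbut-2-enyl]-3,5,7-trimethyl-8-(SEM-oxy)-1H-isochromene-1,6(5H)-dione | BrC/C(C)=C/C[C@]1(C)C(=O)C(C)=C(OCOCC[Si](C)(C)C)c2c1cc(C)oc2=O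
F3 | step 10 | geranyl phenyl sulfone | CC(C)=CCC/C(C)=C/CS(=O)(=O)c1ccccc1
F4 | step 10 | C5′-phenylsulfonyl derivative of 16 (C5′ epimers) | CC(C)=CCC/C(C)=C/C(C/C(C)=C/C[C@]1(C)C(=O)C(C)=C(OCOCC[Si](C)(C)C)c2c1cc(C)oc2=O)S(=O)(=O)c1ccccc1
F5 | step 7 | (5R)-enantiomer of 11 | CC(C)=CC[C@@]1(C)C(=O)C(C)=C(OCOCC[Si](C)(C)C)c2c1cc(C)oc2=O
F6 | step 8 | (5S)-5-(2-hydroperoxy-3-methylbut-3-enyl)-3,5,7-trimethyl-8-(SEM-oxy)-1H-isochromene-1,6(5H)-dione (C2′ epimers) | C=C(C)C(OO)C[C@]1(C)C(=O)C(C)=C(OCOCC[Si](C)(C)C)c2c1cc(C)oc2=O
F7 | step 8 | (5S)-5-(2-hydroxy-3-methylbut-3-enyl)-3,5,7-trimethyl-8-(SEM-oxy)-1H-isochromene-1,6(5H)-dione (C2′ epimers) | C=C(C)C(O)C[C@]1(C)C(=O)C(C)=C(OCOCC[Si](C)(C)C)c2c1cc(C)oc2=O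
F8 | step 8 | diethyl phosphate of F7 (C2′ epimers) | C=C(C)C(OP(=O)(OCC)OCC)C[C@]1(C)C(=O)C(C)=C(OCOCC[Si](C)(C)C)c2c1cc(C)oc2=O
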